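In a one-step world each point of substrate lost is a point of target, so before planning I asked how far the alpha and zeta runs stood from that world, and whether a flask at the middle charge was worth leaving beyond winter's 30 h.

| flask | substrate | remark | time |
|---|---|---|---|
| alpha | 0.034 M | run made earlier |  |
| zeta | 0.075 M | run made earlier |  |
| winter | 0.050 M |  | 30 h |
| dawn | 0.050 M |  | 40 h |

- alpha (time / h: target / %, substrate / %): 4.00: 11.1, 76.1; 8.00: 20.6, 60.1; 12.0: 27.3, 49.4; 15.0: 29.9, 40.6; 20.0: 36.4, 36.2; 25.0: 39.7, 30.1; 30.0: 40.9, 28.7
- zeta (time / h: target / %, substrate / %): 1.50: 4.6, 90.4; 5.00: 14.3, 71.9; 8.00: 19.7, 60.2; 12.0: 26.7, 49.1; 20.0: 35.7, 35.3; 25.0: 38.2, 31.6; 30.0: 39.4, 25.8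

(each reading ± 1 percentage point)



1. which of the two there is more of at the end, winter (target / third isomer)
2. which of the two there is more of at the end, dawn (target / third isomer)
3. target at the end, in percent of the substrate charged, winter
4. target at the end, in percent of the substrate charged, dawn

The charge looked like a weak lever: at 30.0 h alpha held 40.9% of target and zeta 39.4%, a gap of 1.5 percentage points against a scatter of 1 point per reading, so I pooled the two runs and looked at time. Between 20.0 h and 30.0 h they gained on average 4.1 points of target while substrate fell from 35.8% to 27.2% of the charge, and I took their ratio, the late return, meaning net target gained per fraction of substrate lost across that span (a net selectivity averaged over the span, not an instantaneous one), as 0.482, a reading that carries the scatter and stands below the one-step value; holding it frozen beyond that span was my assumption. Letting substrate shrink by the same proportion over the next ten hours put it at 20.8% at 40 h, so dawn stood to gain 3.1 points and reach 43.3% of target; I resolved to charge 0.050 M and leave it the extra time. The forecast said 40.3% for winter and 42% for dawn, target ahead in both, and of target's slowing rise it wrote: “It may be near a plateau, or it may leak slowly to the third isomer.” My dawn figure stood above its own.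

    target ⇌ isomer of the product B (K = 0.730, k = 4.40 × 10⁻⁶ s⁻¹)
    substrate ⇌ target (K = 15.0, k = 1.00 × 10⁻⁵ s⁻¹)
    substrate ⇌ isomer of the product A (K = 2.30, k = 3.30 × 10⁻⁷ s⁻¹)
    substrate ⇌ third isomer (K = 0.620, k = 9.70 × 10⁻⁶ s⁻¹)

Winter gave 40.8% of target and dawn 44.3%, and at 40.0 h dawn was still making target 1.70 times faster than using it up, each step taken net. From winter to dawn substrate fell from 27% to 21%, which the late return turns into 2.5 points of target against the 3.5 points found. Read at 6.0 d, the same flask had 5.71% of substrate left, for which the late return, counted on from dawn's 44.3%, gives 51.8% of target, and that flask held 52.0%.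

(The readings were generated by integration for substances that don't exist, noise included.)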